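**Retrosynthetic overview**
1. The target comes from its 5-O-tosylate by S–O hydrolysis, done in the same flask as the ring closure.
2. Ring C is the only ring built and it is formed last. O1–C2 comes from cyclodehydration. C3–C4 comes from a carbene-catalysed crossed benzoin that joins two carbonyl carbons: an acyl anion at C3 (Breslow intermediate of a ring B aryl glyoxal) attacks the formyl carbon C4 of a ring A salicylaldehyde.
3. The ring B glyoxal hydrate comes from acetovanillone by Riley oxidation.
4. The ring A aldehyde comes from 2,4,6-trihydroxybenzaldehyde: Br then OMe at the future C8, prenyl on the para OH (future O7), and tosyl on the less hindered ortho OH (future 5-OH), so that only the future O1 can cyclise.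
5. Rings A and B are bought as aromatics. The route is convergent: 4 steps plus 1 step, then the union.

Assumption: the SMILES contains no stereocentre and no stereogenic double bond, so the target is achiral and the request for a single enantiomer needs no stereocontrol.

**Route**

Step 1
Reactants: 1 2,4,6-trihydroxybenzaldehyde
Product: 2 3-bromo-2,4,6-trihydroxybenzaldehyde
Conditions: N-bromosuccinimide (1.0 equiv), MeCN, −20 to 0 °C, dark
Reagents that add atoms: N-bromosuccinimide, O=C1CCC(=O)N1Br
Why: Electrophilic aromatic bromination; the two open ring positions of 1 are equivalent, so one equivalent at low temperature gives a single monobromide, and the first bromine slows a second substitution.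

Step 2
Reactants: 2 3-bromo-2,4,6-trihydroxybenzaldehyde
Product: 3 2,4,6-trihydroxy-3-methoxybenzaldehyde
Conditions: NaOMe (6 equiv, 25% in MeOH), CuBr (20 mol %), DMF, 105 °C, N2; then cold 2 M HCl
Reagents that add atoms: sodium methoxide, [Na+].[O-]C
Why: Copper-catalysed Ullmann-type C–O coupling of an ortho-bromophenolate, the reaction type that turns 5-bromovanillin into syringaldehyde and 6-bromo-5,7-dihydroxyflavone into its 6-methoxy analogue; the formyl group is shielded as part of the triphenolate.

Step 3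
Reactants: 3 2,4,6-trihydroxy-3-methoxybenzaldehyde
Product: 4 2,6-dihydroxy-3-methoxy-4-(3-methylbut-2-enyloxy)benzaldehyde
Conditions: prenyl bromide (1.05 equiv), K2CO3 (1.1 equiv), acetone, 0 °C to rt
Reagents that add atoms: prenyl bromide (1-bromo-3-methylbut-2-ene), CC(C)=CCBr
Why: Williamson ether synthesis under acidity control; the 4-OH is para to the formyl group and is the only OH not hydrogen-bonded to it, so it is ionised and O-alkylated first.

Step 4
Reactants: 4 2,6-dihydroxy-3-methoxy-4-(3-methylbut-2-enyloxy)benzaldehyde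
Product: 5 2-formyl-3-hydroxy-4-methoxy-5-(3-methylbut-2-enyloxy)phenyl 4-methylbenzenesulfonate
Conditions: TsCl (1.05 equiv), K2CO3 (1.2 equiv), acetone, 0 °C to rt
Reagents that add atoms: 4-methylbenzenesulfonyl chloride, Cc1ccc(cc1)S(=O)(=O)Cl
Why: Sterically controlled O-sulfonylation; the 6-OH has one ortho neighbour and the 2-OH has two (CHO and OMe), so the 6-OH reacts and the 2-OH stays chelated, while the sulfonate, unlike a silyl or acyl group, cannot migrate to a neighbouring alkoxide in step 6 and makes the aldehyde more electrophilic.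

Step 5
Reactants: 6 acetovanillone (1-(4-hydroxy-3-methoxyphenyl)ethan-1-one)
Product: 7 2,2-dihydroxy-1-(4-hydroxy-3-methoxyphenyl)ethan-1-one (aryl glyoxal hydrate)
Conditions: SeO2 (1.1 equiv), 1,4-dioxane/H2O 20:1, 100 °C; hot filtration, crystallise from water
Reagents that add atoms: selenium dioxide, O=[Se]=O; water, O
Why: Riley oxidation of an aryl methyl ketone (ene reaction of the enol, then [2,3]-shift) to the keto-aldehyde, isolated as its stable hydrate; a free para-phenol is tolerated, as in the preparation of 4-hydroxyphenylglyoxal hydrate.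

Step 6
Reactants: 5 2-formyl-3-hydroxy-4-methoxy-5-(3-methylbut-2-enyloxy)phenyl 4-methylbenzenesulfonate; 7 2,2-dihydroxy-1-(4-hydroxy-3-methoxyphenyl)ethan-1-one
Product: 10 3,5-dihydroxy-2-(4-hydroxy-3-methoxyphenyl)-8-methoxy-7-(3-methylbut-2-enyloxy)-4H-chromen-4-one (target), via crossed-benzoin ketol 8 (not isolated), via 5-O-tosyl flavonol 9 (not isolated)
Conditions: 2-(pentafluorophenyl)-6,7-dihydro-5H-pyrrolo[2,1-c][1,2,4]triazol-2-ium tetrafluoroborate (20 mol %), iPr2NEt (1 equiv), 4 Å MS, THF, 40 °C, argon, 7 (1.5 equiv) added over 8 h; once 8 is consumed, 2 M aq NaOH (8 equiv), 45 °C; then 1 M HCl to pH 4, 0 °C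
Reagents that add atoms: none
Why: Proposed new method: the carbene adds to the most electrophilic carbonyl present, the aldehyde carbon of 7, and proton transfer gives an aroyl-substituted Breslow intermediate, that is an acyl anion at the future C3, which attacks the hydrogen-bond-activated formyl carbon (future C4) of 5, an ortho,ortho'-disubstituted electron-rich aldehyde too hindered to homodimerise; ketol 8 closes through its only free phenol onto the activated aryl ketone (C2), and the enediolate expels the hemiketal hydroxyl (E1cB) to give the aromatic pyranone 9 irreversibly, which drains the reversible glyoxal homo-benzoin, and the opposite crossed selectivity would give the enediol tautomer of 8 and hence the same 9; the closest known reaction types are the chemoselective carbene-catalysed crossed benzoin with ortho-substituted benzaldehydes as acceptors, the cyanide-catalysed benzoin of phenylglyoxal, the Stetter reaction of glyoxamides, and the cyclodehydration of 2-hydroxy-1,3-diaryl-1,3-diones that ends Allan–Robinson flavonol syntheses; methanol-free aqueous NaOH then cleaves the sulfonate at sulfur without forming a methylating agent and without touching the prenyl ether, and the single transient stereocentre of 8 is destroyed.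

**Compound list**
1 | 2,4,6-trihydroxybenzaldehyde | O=Cc1c(O)cc(O)cc1O | starting material
2 | 3-bromo-2,4,6-trihydroxybenzaldehyde | O=Cc1c(O)cc(O)c(Br)c1O | intermediate
3 | 2,4,6-trihydroxy-3-methoxybenzaldehyde | O=Cc1c(O)cc(O)c(OC)c1O | intermediate
4 | 2,6-dihydroxy-3-methoxy-4-(3-methylbut-2-enyloxy)benzaldehyde | O=Cc1c(O)cc(OCC=C(C)C)c(OC)c1O | intermediate
5 | 2-formyl-3-hydroxy-4-methoxy-5-(3-methylbut-2-enyloxy)phenyl 4-methylbenzenesulfonate | O=Cc1c(OS(=O)(=O)c2ccc(C)cc2)cc(OCC=C(C)C)c(OC)c1O | intermediate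
6 | acetovanillone, 1-(4-hydroxy-3-methoxyphenyl)ethan-1-one | CC(=O)c1ccc(O)c(OC)c1 | starting material
7 | 2,2-dihydroxy-1-(4-hydroxy-3-methoxyphenyl)ethan-1-one | OC(O)C(=O)c1ccc(O)c(OC)c1 | intermediate
8 | 2-[1-hydroxy-3-(4-hydroxy-3-methoxyphenyl)-2,3-dioxopropyl]-3-hydroxy-4-methoxy-5-(3-methylbut-2-enyloxy)phenyl 4-methylbenzenesulfonate (racemic, not isolated) | OC(C(=O)C(=O)c1ccc(O)c(OC)c1)c1c(O)c(OC)c(OCC=C(C)C)cc1OS(=O)(=O)c1ccc(C)cc1 | intermediate
9 | 3-hydroxy-2-(4-hydroxy-3-methoxyphenyl)-8-methoxy-7-(3-methylbut-2-enyloxy)-4-oxo-4H-chromen-5-yl 4-methylbenzenesulfonate (not isolated) | COc1cc(-c2oc3c(OC)c(OCC=C(C)C)cc(OS(=O)(=O)c4ccc(C)cc4)c3c(=O)c2O)ccc1O | intermediate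
10 | 3,5-dihydroxy-2-(4-hydroxy-3-methoxyphenyl)-8-methoxy-7-(3-methylbut-2-enyloxy)-4H-chromen-4-one (achiral) | COc1cc(-c2oc3c(OC)c(OCC=C(C)C)cc(O)c3c(=O)c2O)ccc1O | target

**Step count**
- Total steps: 6
- Longest linear sequence: 5 steps (1 → 2 → 3 → 4 → 5 → 10)

**Three steps most likely to fail**

**Step 6.**
- Risks: the glyoxal may self-condense; it may isomerise through the carbene to a mandelate ester; aldehyde 5 may be too poor an acceptor.
- The fallback sets out from 5 and comes back at 10. It replaces the catalytic acyl anion by a nitronate as a stoichiometric acyl anion equivalent.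
- Commercial (E)-2-methoxy-4-(2-nitroethenyl)phenol is tosylated (TsCl, K2CO3, acetone) to 2-methoxy-4-[(E)-2-nitroethenyl]phenyl 4-methylbenzenesulfonate F1.
- Compounds 5 and F1 are treated with 1,4-diazabicyclo[2.2.2]octane (0.5 equiv, MeCN, 40 °C). Oxa-Michael addition through the only free phenol, intramolecular Henry reaction and dehydration give racemic 8-methoxy-2-[3-methoxy-4-(tosyloxy)phenyl]-7-(3-methylbut-2-enyloxy)-3-nitro-2H-chromen-5-yl 4-methylbenzenesulfonate F2.
- 30% H2O2 and NaOH in THF at 0 °C epoxidise the nitroalkene, not the prenyl alkene, to the 3,4-epoxy-3-nitroflavan bis-tosylate F3.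
- Hydroperoxide opens F3 at C4 with loss of nitrite. Base-induced O–O cleavage and enolisation then give the 5,4'-bis-O-tosyl flavonol F4.
- 2 M aq NaOH in THF at 45 °C under argon, then acidification, gives 10.

**Step 2.**
- Risks: hydrodebromination, or sluggish coupling on the very electron-rich triphenolate.
- The fallback sets out from 1 and comes back at 4. It replaces halogenation and coupling by a phenol ortho-oxygenation after the prenyl group is in place.
- Compound 1 with prenyl bromide and K2CO3 in acetone gives the symmetrical 2,6-dihydroxy-4-(3-methylbut-2-enyloxy)benzaldehyde F5.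
- 2-Iodoxybenzoic acid in DMF at rt delivers oxygen ortho to a phenol; both such sites are equivalent. The product is 2-hydroxy-4-(3-methylbut-2-enyloxy)-5,6-dioxocyclohexa-1,3-diene-1-carbaldehyde F6.
- F6 is reduced in the same flask with Na2S2O4 to 2,3,6-trihydroxy-4-(3-methylbut-2-enyloxy)benzaldehyde F7.
- MeI (1.0 equiv) and Li2CO3 in DMF methylate the only non-chelated hydroxyl (3-OH) to give 4.

**Step 4.**
- Risk: the 6-OH over 2-OH selectivity rests on sterics only, and the wrong isomer would lead to the 6-methoxy flavonol.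
- The fallback sets out from 1 and comes back at 5. It fixes the pattern by constitution: the original formyl carbon becomes the site of the 8-oxygen.
- TsCl (1.0 equiv) and K2CO3 in acetone at 0 °C sulfonylate the only non-chelated para OH of 1, giving 4-formyl-3,5-dihydroxyphenyl 4-methylbenzenesulfonate F8.
- Prenyl bromide and K2CO3 in DMF alkylate one of the two equivalent ortho hydroxyls, giving 4-formyl-3-hydroxy-5-(3-methylbut-2-enyloxy)phenyl 4-methylbenzenesulfonate F9.
- Dakin oxidation (30% H2O2, Na2CO3, THF/H2O, 0 °C) gives 3,4-dihydroxy-5-(3-methylbut-2-enyloxy)phenyl 4-methylbenzenesulfonate F10.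
- Ortho-specific Casnati–Skattebøl formylation (MgCl2, Et3N, paraformaldehyde, MeCN, reflux) can only reach the single open position ortho to a phenol. It gives 2-formyl-3,4-dihydroxy-5-(3-methylbut-2-enyloxy)phenyl 4-methylbenzenesulfonate F11.
- MeI (1.0 equiv) and K2CO3 in DMF methylate the non-chelated hydroxyl to give 5.

**Further compounds**
F1 | step 6 | 2-methoxy-4-[(E)-2-nitroethenyl]phenyl 4-methylbenzenesulfonate | COc1cc(/C=C/[N+](=O)[O-])ccc1OS(=O)(=O)c1ccc(C)cc1
F2 | step 6 | 8-methoxy-2-[3-methoxy-4-(tosyloxy)phenyl]-7-(3-methylbut-2-enyloxy)-3-nitro-2H-chromen-5-yl 4-methylbenzenesulfonate (racemic) | COc1cc(C2Oc3c(OC)c(OCC=C(C)C)cc(OS(=O)(=O)c4ccc(C)cc4)c3C=C2[N+](=O)[O-])ccc1OS(=O)(=O)c1ccc(C)cc1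
F3 | step 6 | 3,4-epoxy-3-nitroflavan bis-tosylate (racemic, relative configuration of no consequence) | COc1cc(C2Oc3c(OC)c(OCC=C(C)C)cc(OS(=O)(=O)c4ccc(C)cc4)c3C3OC23[N+](=O)[O-])ccc1OS(=O)(=O)c1ccc(C)cc1
F4 | step 6 | 5,4'-bis-O-tosyl flavonol | COc1cc(-c2oc3c(OC)c(OCC=C(C)C)cc(OS(=O)(=O)c4ccc(C)cc4)c3c(=O)c2O)ccc1OS(=O)(=O)c1ccc(C)cc1
F5 | step 2 | 2,6-dihydroxy-4-(3-methylbut-2-enyloxy)benzaldehyde | O=Cc1c(O)cc(OCC=C(C)C)cc1O
F6 | step 2 | 2-hydroxy-4-(3-methylbut-2-enyloxy)-5,6-dioxocyclohexa-1,3-diene-1-carbaldehyde | O=CC1=C(O)C=C(OCC=C(C)C)C(=O)C1=O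
F7 | step 2 | 2,3,6-trihydroxy-4-(3-methylbut-2-enyloxy)benzaldehyde | O=Cc1c(O)cc(OCC=C(C)C)c(O)c1O
F8 | step 4 | 4-formyl-3,5-dihydroxyphenyl 4-methylbenzenesulfonate | O=Cc1c(O)cc(OS(=O)(=O)c2ccc(C)cc2)cc1O
F9 | step 4 | 4-formyl-3-hydroxy-5-(3-methylbut-2-enyloxy)phenyl 4-methylbenzenesulfonate | O=Cc1c(O)cc(OS(=O)(=O)c2ccc(C)cc2)cc1OCC=C(C)C
F10 | step 4 | 3,4-dihydroxy-5-(3-methylbut-2-enyloxy)phenyl 4-methylbenzenesulfonate | Oc1cc(OS(=O)(=O)c2ccc(C)cc2)cc(OCC=C(C)C)c1O
F11 | step 4 | 2-formyl-3,4-dihydroxy-5-(3-methylbut-2-enyloxy)phenyl 4-methylbenzenesulfonate | O=Cc1c(OS(=O)(=O)c2ccc(C)cc2)cc(OCC=C(C)C)c(O)c1O
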